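**Strategy.** The oxolane ring is closed by forming its C3–C4 bond in a radical 5-exo-trig cyclisation. The precursor is an open-chain epoxy cinnamyl ether in which only the aryl-bearing carbon (later C2) is stereodefined. Cp2TiCl opens the terminal epoxide to a secondary radical at the future C3, which keeps its oxygen as the hydroxymethyl group. This radical adds to the cinnamyl double bond, whose far carbon becomes the benzylic CH2. The step exploits the C3–CH2OH and C4–CH2Ar branches of the oxolane, erases the epoxide stereocentre so that both epimers converge, and sets C3 and C4 from C2 alone. Both halves come from an aryl aldehyde and vinylmagnesium bromide.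

Key step: step 7

Remark on the chemistry: aldehydes 1 and 5 are taken as commercial. The carbinol carbon of 7 and 8 is labelled S and the same carbon in 9 and 10 is labelled R. This is a change of CIP priorities only, not of spatial arrangement. The enantiomeric purity of the target rests on the kinetic resolution in step 5.

**Step 1**
Reactants: 1 3-hydroxy-4,5-dimethoxybenzaldehyde
Product: 2 3,4-dimethoxy-5-(triisopropylsilyloxy)benzaldehyde
Conditions: TIPSCl (1.2 equiv), imidazole (2.5 equiv), DMF, rt
Reagents that add atoms: triisopropylsilyl chloride, CC(C)[Si](Cl)(C(C)C)C(C)C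
Why: Imidazole-promoted silyl ether formation masks the phenol for the Grignard and alkoxide steps, and the hindered aryl TIPS ether should survive PBr3, NaH in THF and Cp2TiCl.

**Step 2**
Reactants: 2 3,4-dimethoxy-5-(triisopropylsilyloxy)benzaldehyde
Product: 3 rac-1-[3,4-dimethoxy-5-(triisopropylsilyloxy)phenyl]prop-2-en-1-ol
Conditions: CH2=CHMgBr (1.2 equiv), THF, −20 to 0 °C; sat. aq. NH4Cl
Reagents that add atoms: vinylmagnesium bromide, C=C[Mg]Br
Why: Grignard 1,2-addition to the aldehyde should give the allylic alcohol as a racemate, which is acceptable because this stereocentre is removed in step 3.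

**Step 3**
Reactants: 3 rac-1-[3,4-dimethoxy-5-(triisopropylsilyloxy)phenyl]prop-2-en-1-ol
Product: 4 (E)-3-[3,4-dimethoxy-5-(triisopropylsilyloxy)phenyl]prop-2-en-1-yl bromide
Conditions: PBr3 (0.4 equiv), Et2O, 0 °C, short reaction time; cold aq. NaHCO3 wash; used crude at once
Reagents that add atoms: phosphorus tribromide, BrP(Br)Br
Why: Bromination of a 1-arylallyl alcohol with allylic transposition (SN2'-type collapse of the activated phosphite at the alkene terminus) should deliver the conjugated, thermodynamically preferred (E)-cinnamyl bromide.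

**Step 4**
Reactants: 5 3,4,5-trimethoxybenzaldehyde
Product: 6 rac-1-(3,4,5-trimethoxyphenyl)prop-2-en-1-ol
Conditions: CH2=CHMgBr (1.2 equiv), THF, −20 to 0 °C; sat. aq. NH4Cl
Reagents that add atoms: vinylmagnesium bromide, C=C[Mg]Br
Why: Grignard 1,2-addition to the aldehyde should give the racemic secondary allylic alcohol that is resolved in step 5.

**Step 5**
Reactants: 6 rac-1-(3,4,5-trimethoxyphenyl)prop-2-en-1-ol
Product: 7 (S)-[(2R)-oxiran-2-yl](3,4,5-trimethoxyphenyl)methanol (erythro epoxy alcohol)
Conditions: Ti(OiPr)4 (0.2 equiv), L-(+)-diisopropyl tartrate (0.24 equiv), tBuOOH (0.45 equiv, isooctane), 4 Å MS, CH2Cl2, −20 °C; chromatographic separation from unreacted alcohol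
Reagents that add atoms: tert-butyl hydroperoxide, CC(C)(C)OO
Why: In the Sharpless kinetic resolution (Katsuki–Sharpless epoxidation of a secondary allylic alcohol) the L-(+)-tartrate catalyst should epoxidise the (R)-enantiomer much faster than the (S)-enantiomer and erythro-selectively, so that stopping below half conversion gives 7 with the carbinol configuration needed for C2, while the new epoxide stereocentre is of no consequence later.

**Step 6**
Reactants: 7 (S)-[(2R)-oxiran-2-yl](3,4,5-trimethoxyphenyl)methanol; 4 (E)-3-[3,4-dimethoxy-5-(triisopropylsilyloxy)phenyl]prop-2-en-1-yl bromide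
Product: 8 (2R)-2-[(S)-({(2E)-3-[3,4-dimethoxy-5-(triisopropylsilyloxy)phenyl]prop-2-en-1-yl}oxy)(3,4,5-trimethoxyphenyl)methyl]oxirane
Conditions: NaH (1.1 equiv), THF, −20 °C; then 4 (1.2 equiv), Bu4NI (cat.), −20 to 0 °C
Reagents that add atoms: none
Why: Williamson ether synthesis, in which fast SN2 capture of the sodium alkoxide by the primary allylic bromide in cold THF should outrun Payne rearrangement and leave the carbinol C–O bond, and hence its configuration, untouched.

**Step 7**
Reactants: 8 (2R)-2-[(S)-({(2E)-3-[3,4-dimethoxy-5-(triisopropylsilyloxy)phenyl]prop-2-en-1-yl}oxy)(3,4,5-trimethoxyphenyl)methyl]oxirane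
Product: 9 [(2R,3S,4S)-4-{[3,4-dimethoxy-5-(triisopropylsilyloxy)phenyl]methyl}-2-(3,4,5-trimethoxyphenyl)oxolan-3-yl]methanol
Conditions: Cp2TiCl2 (2.5 equiv), Zn dust, THF, rt (green Cp2TiCl solution added dropwise to 8); then 1 M HCl, 0 °C
Reagents that add atoms: none
Why: Cp2TiCl (trivalent titanium) transfers one electron to the epoxide and the C–O bond to the more substituted carbon breaks homolytically, giving a secondary β-titanoxy radical at the future C3 that adds to the cinnamyl double bond; the benzylic radical formed is captured by a second Cp2TiCl, and HCl protonates the O–Ti and C–Ti bonds with return of Cp2TiCl2. The closest known reaction type is the Nugent–RajanBabu reductive epoxide opening with radical cyclisation, which is established for epoxy allyl and cinnamyl ethers. The oxolane ring closes in the 5-exo-trig mode, favoured over 6-endo closure by the chair-like Beckwith–Houk transition state and by benzylic stabilisation of the adduct radical. C2 is the only stereocentre that survives radical formation and controls both new ones: its trimethoxyphenyl group sits pseudo-equatorial, which places it trans to the CH2OTi group on C3 (new centre S) and puts the C3 and C4 substituents cis (new centre S), as expected for a radical substituted at the radical carbon. The step needs regioselective opening to the secondary radical and ring closure faster than capture of that radical by titanium, which the styrene-type acceptor and the slow addition of Cp2TiCl should secure. It is stereoconvergent because the epoxide carbon becomes planar, so either epimer of 8 at that carbon should give the same product.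

**Step 8**
Reactants: 9 [(2R,3S,4S)-4-{[3,4-dimethoxy-5-(triisopropylsilyloxy)phenyl]methyl}-2-(3,4,5-trimethoxyphenyl)oxolan-3-yl]methanol
Product: 10 [(2R,3S,4S)-4-[(3-hydroxy-4,5-dimethoxyphenyl)methyl]-2-(3,4,5-trimethoxyphenyl)oxolan-3-yl]methanol
Conditions: Bu4NF (1.1 equiv), AcOH (1.1 equiv), THF, 0 °C to rt
Reagents that add atoms: none
Why: Fluoride-mediated desilylation of the aryl silyl ether, buffered with acetic acid to protect the electron-rich phenol, should free the phenol without touching any stereocentre.

**Compound list**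
1 | 3-hydroxy-4,5-dimethoxybenzaldehyde | COc1cc(C=O)cc(O)c1OC | starting material
2 | 3,4-dimethoxy-5-(triisopropylsilyloxy)benzaldehyde | COc1cc(C=O)cc(O[Si](C(C)C)(C(C)C)C(C)C)c1OC | intermediate
3 | rac-1-[3,4-dimethoxy-5-(triisopropylsilyloxy)phenyl]prop-2-en-1-ol | COc1cc(C(O)C=C)cc(O[Si](C(C)C)(C(C)C)C(C)C)c1OC | intermediate
4 | (E)-3-[3,4-dimethoxy-5-(triisopropylsilyloxy)phenyl]prop-2-en-1-yl bromide | COc1cc(/C=C/CBr)cc(O[Si](C(C)C)(C(C)C)C(C)C)c1OC | intermediate
5 | 3,4,5-trimethoxybenzaldehyde | COc1cc(C=O)cc(OC)c1OC | starting material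
6 | rac-1-(3,4,5-trimethoxyphenyl)prop-2-en-1-ol | COc1cc(C(O)C=C)cc(OC)c1OC | intermediate
7 | (S)-[(2R)-oxiran-2-yl](3,4,5-trimethoxyphenyl)methanol | COc1cc([C@H](O)[C@H]2CO2)cc(OC)c1OC | intermediate
8 | (2R)-2-[(S)-({(2E)-3-[3,4-dimethoxy-5-(triisopropylsilyloxy)phenyl]prop-2-en-1-yl}oxy)(3,4,5-trimethoxyphenyl)methyl]oxirane | COc1cc(/C=C/CO[C@@H](c2cc(OC)c(OC)c(OC)c2)[C@H]2CO2)cc(O[Si](C(C)C)(C(C)C)C(C)C)c1OC | intermediate
9 | [(2R,3S,4S)-4-{[3,4-dimethoxy-5-(triisopropylsilyloxy)phenyl]methyl}-2-(3,4,5-trimethoxyphenyl)oxolan-3-yl]methanol | COc1cc(C[C@@H]2CO[C@@H](c3cc(OC)c(OC)c(OC)c3)[C@@H]2CO)cc(O[Si](C(C)C)(C(C)C)C(C)C)c1OC | intermediate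
10 | [(2R,3S,4S)-4-[(3-hydroxy-4,5-dimethoxyphenyl)methyl]-2-(3,4,5-trimethoxyphenyl)oxolan-3-yl]methanol | COc1cc(C[C@@H]2CO[C@@H](c3cc(OC)c(OC)c(OC)c3)[C@@H]2CO)cc(O)c1OC | target

**Step count.** Total: 8 steps. Longest linear sequence: 6 steps (1 → 2 → 3 → 4 → 8 → 9 → 10).

**Steps most likely to fail**

Step 7. The first radical may be captured by a second titanium before it cyclises, which would be followed by β-elimination of the titanoxy group (net deoxygenation to the allyl ether). Control of the cis relationship at C3/C4 may also be incomplete. The fallback sets out from 8 and comes back at 9, closing the same ring bond by a tin hydride chain in which no metal can intercept the radical. Acid-catalysed hydrolysis of the epoxide (cat. HClO4, THF/H2O, rt) should give (2R,3S)-3-({(2E)-3-[3,4-dimethoxy-5-(triisopropylsilyloxy)phenyl]prop-2-en-1-yl}oxy)-3-(3,4,5-trimethoxyphenyl)propane-1,2-diol F1; the configuration of its secondary carbinol is immaterial. 1,1'-Thiocarbonyldiimidazole (THF, 60 °C) should convert it into the cyclic thionocarbonate (4R)-4-[(S)-({(2E)-3-[3,4-dimethoxy-5-(triisopropylsilyloxy)phenyl]prop-2-en-1-yl}oxy)(3,4,5-trimethoxyphenyl)methyl]-1,3-dioxolane-2-thione F2. Slow addition of Bu3SnH with AIBN (toluene, 90 °C) should add the stannyl radical to sulfur and cleave the secondary C–O bond (Barton–McCombie-type fragmentation). The same type of secondary radical then closes 5-exo-trig and is reduced by the stannane to O-{[(2R,3S,4S)-4-{[3,4-dimethoxy-5-(triisopropylsilyloxy)phenyl]methyl}-2-(3,4,5-trimethoxyphenyl)oxolan-3-yl]methyl} S-(tributylstannyl) thiocarbonate F3. Mild aqueous base should hydrolyse F3 to 9.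

Step 5. The rate difference between the enantiomers of a slowly reacting terminal vinyl carbinol may be too small, which would erode the enantiomeric purity of the epoxy alcohol. The fallback sets out from 6 and comes back at 7, separating resolution from epoxidation. Candida antarctica lipase B (Novozym 435) with vinyl acetate in toluene at 30 °C should acylate the (R)-enantiomer selectively (Kazlauskas rule) to (R)-1-(3,4,5-trimethoxyphenyl)prop-2-en-1-yl acetate F4. Methanolysis (K2CO3, MeOH, 0 °C) should give (R)-1-(3,4,5-trimethoxyphenyl)prop-2-en-1-ol F5. A matched Sharpless epoxidation of F5 (Ti(OiPr)4, L-(+)-diisopropyl tartrate, tBuOOH, 4 Å MS, CH2Cl2, −20 °C), now run to full conversion, should give 7.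

Step 6. The alkoxide may undergo Payne rearrangement to the isomeric 2,3-epoxy alcohol before it is alkylated, and the electron-rich cinnamyl bromide may decompose. The fallback sets out from 3 and 7 and comes back at 8, avoiding both the free alkoxide and bromide 4. Acetylation of 3 (Ac2O, pyridine, cat. DMAP, CH2Cl2) should give rac-1-[3,4-dimethoxy-5-(triisopropylsilyloxy)phenyl]prop-2-en-1-yl acetate F6. A Tsuji–Trost allylic etherification of 7 with F6 (Et2Zn 0.5 equiv, Pd(OAc)2 5 mol%, 2-(di-tert-butylphosphino)biphenyl, THF, rt) should proceed through the aryl-substituted π-allyl complex formed by zerovalent palladium. The zinc-bound alkoxide should attack its unsubstituted terminus and give the linear (E)-ether 8 with the carbinol configuration retained.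

**Further compounds**
F1 | step 7 | (2R,3S)-3-({(2E)-3-[3,4-dimethoxy-5-(triisopropylsilyloxy)phenyl]prop-2-en-1-yl}oxy)-3-(3,4,5-trimethoxyphenyl)propane-1,2-diol | COc1cc(/C=C/CO[C@@H](c2cc(OC)c(OC)c(OC)c2)[C@H](O)CO)cc(O[Si](C(C)C)(C(C)C)C(C)C)c1OC
F2 | step 7 | (4R)-4-[(S)-({(2E)-3-[3,4-dimethoxy-5-(triisopropylsilyloxy)phenyl]prop-2-en-1-yl}oxy)(3,4,5-trimethoxyphenyl)methyl]-1,3-dioxolane-2-thione | COc1cc(/C=C/CO[C@@H](c2cc(OC)c(OC)c(OC)c2)[C@H]2COC(=S)O2)cc(O[Si](C(C)C)(C(C)C)C(C)C)c1OC
F3 | step 7 | O-{[(2R,3S,4S)-4-{[3,4-dimethoxy-5-(triisopropylsilyloxy)phenyl]methyl}-2-(3,4,5-trimethoxyphenyl)oxolan-3-yl]methyl} S-(tributylstannyl) thiocarbonate | COc1cc(C[C@@H]2CO[C@@H](c3cc(OC)c(OC)c(OC)c3)[C@@H]2COC(=O)S[Sn](CCCC)(CCCC)CCCC)cc(O[Si](C(C)C)(C(C)C)C(C)C)c1OC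
F4 | step 5 | (R)-1-(3,4,5-trimethoxyphenyl)prop-2-en-1-yl acetate | CC(=O)O[C@H](C=C)c1cc(OC)c(OC)c(OC)c1
F5 | step 5 | (R)-1-(3,4,5-trimethoxyphenyl)prop-2-en-1-ol | C=C[C@@H](O)c1cc(OC)c(OC)c(OC)c1
F6 | step 6 | rac-1-[3,4-dimethoxy-5-(triisopropylsilyloxy)phenyl]prop-2-en-1-yl acetate | CC(=O)OC(C=C)c1cc(OC)c(OC)c(O[Si](C(C)C)(C(C)C)C(C)C)c1
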